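Links form when first end groups meet second end groups, and the flasks below, all with equal charges, are to be ranked by the links they hold at the end. Third end groups also take second end groups, and the idle adduct, counted among the links, binds more of them.

| flask | first end groups | second end groups | third end groups | remark | time |
|---|---|---|---|---|---|
| gamma | 0.075 M | 0.075 M | 0.0187 M | run made earlier |  |
| epsilon | 0.037 M | 0.075 M | 0.0187 M | run made earlier |  |
| zeta | 0.056 M | 0.075 M | 0.0187 M | run made earlier |  |
| eta | 0.075 M | 0.15 M | 0.0187 M | run made earlier |  |
| amber | 0.075 M | 0.0750 M (fed, over 25 min) | 0.0187 M | all else is in the flask from the start; the feed brings no volume worth counting | 30 min |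
| green | 0.075 M | 0.0750 M | 0.0187 M (fed, over 25 min) | all else is in the flask from the start; the feed brings no volume worth counting | 30 min |
| ochre | 0.075 M | 0.0750 M | 0.0187 M (fed, over 2.5 min) | all else is in the flask from the start; the feed brings no volume worth counting | 30 min |
| blue | 0.075 M | 0.0750 M (in portions, 4, over 25 min) | 0.0187 M | first portion at the start, last at 25 min | 30 min |
| violet | 0.075 M | 0.0750 M | 0.0187 M | everything together at the start | 30 min |

| run | time / min | links / % | first end groups / % |
|---|---|---|---|
| gamma | 4.00 | 14.0 | 85.7 |
| gamma | 8.00 | 22.4 | 77.5 |
| gamma | 12.0 | 28.0 | 71.7 |
| gamma | 15.0 | 31.3 | 68.2 |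
| gamma | 20.0 | 35.2 | 63.5 |
| gamma | 25.0 | 38.7 | 59.9 |
| gamma | 30.0 | 40.9 | 56.8 |
| epsilon | 3.00 | 12.4 | 88.2 |
| epsilon | 4.00 | 15.5 | 84.5 |
| epsilon | 6.00 | 20.6 | 79.6 |
| epsilon | 10.0 | 29.8 | 70.2 |
| epsilon | 15.0 | 37.9 | 61.7 |
| epsilon | 25.0 | 49.4 | 49.9 |
| epsilon | 40.0 | 60.6 | 37.9 |
| zeta | 5.00 | 17.3 | 83.2 |
| zeta | 10.0 | 27.2 | 72.4 |
| zeta | 15.0 | 34.2 | 65.5 |
| zeta | 20.0 | 39.5 | 60.4 |
| zeta | 25.0 | 43.1 | 55.5 |
| zeta | 30.0 | 46.5 | 51.6 |
| zeta | 40.0 | 52.4 | 46.4 |
| eta | 3.00 | 22.4 | 77.5 |
| eta | 5.00 | 31.6 | 68.4 |
| eta | 10.0 | 48.3 | 51.7 |
| eta | 20.0 | 64.7 | 34.7 |
| eta | 40.0 | 78.9 | 19.4 |

(scatter of a reading: 0.3 percentage points)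

- in percentages every species weighs as the first end groups in it: one side product counts as two
- for links the idle adduct is counted in
- steps under discussion: first end groups + second end groups -> links; second end groups + third end groups -> links of the second sort; second end groups + links <-> idle adduct; first end groups + links -> side product; 2 third end groups -> self-condensation product

* the best flask by amount of links, in percent of the first end groups charged; "all alike" if 1.5 percentage points covers them all (amber / green / ochre / blue / violet / all alike)
* amount of links at the end, in percent of the first end groups charged, amber
* amount of links at the end, in percent of the first end groups charged, green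
* amount of links at the end, in percent of the first end groups charged, ochre
* amount of links at the end, in percent of the first end groups charged, blue
* amount of links at the end, in percent of the first end groups charged, violet

Two chemists disagree. The bookkeeper says order counts for nothing: the charges are equal, so each flask stands where gamma stood, at 40.9% after 30.0 min. The bookkeeper's zero is the statistical case, in which second end groups meet both kinds of end alike and first end groups take 80.0% of them.

The timekeeper answers from the early rates. Eta's first end groups fall 2.20 times as fast as gamma's on 2.00 times the charge of second end groups, more than the charges allow, so gamma's second end groups were already being taken. Eta gives 23.5 min for the link time, the time in which first end groups fall by a factor e with second end groups held at their full charge (a pseudo-first-order time constant), read as if eta's second end groups stayed at their charge. The rule is that the fraction of first end groups left is the exponential of minus the area under the fraction of second end groups standing, divided by the link time. Gamma's area is 13.3 min, a mean standing fraction of 44.4%.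

My own reckoning follows that rule. In amber, third end groups take the first quarter of the feed, which leaves an area of 10.8 min and links of 36.8%. In green, spreading that toll over the feed adds 3.12 min to gamma's area, giving 50.3%. Amber's figure debits no second end groups for the links themselves, so it stands high, and green's added area carries the same omission.

The forecast, on the timekeeper's side and lower than my figures for both, says green is best because slow feed “lets links form first”: green 47%, ochre 41.3%, violet 40.9%, amber 32.5%, blue 32%.

The flasks give green 45.5%, ochre 41.5%, violet 41.2%, amber 31.8%, blue 29.8%, so green is best and the timekeeper wins. The bookkeeper holds between ochre and violet, 0.3 percentage points apart, inside the margin of 1.5 points.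

    first end groups + second end groups → links (k = 0.0116 /M/s)
    second end groups + third end groups → links of the second sort (k = 0.124 /M/s)
    second end groups + links ⇌ idle adduct, settled at all times (K = 52.0 /M)
    first end groups + links → side product (k = 8.13 × 10⁻⁴ /M/s)
    2 third end groups → self-condensation product (k = 0.0166 /M/s)

By the rule, green's 52.4% of first end groups left means an area under the fraction of second end groups standing 1.14 times violet's and 1.62 times amber's, ratios from which the link time read from eta, 23.5 min, cancels. In green at 6.74 min, the link step used second end groups 2.9 times as fast as the step to links of the second sort. At 30.0 min that ratio in green was 1.3. A neighbour of green charged with 0.13 M of second end groups keeps 29.6% of its first end groups, which by the rule is 1.88 times green's area on 1.73 times green's charge of second end groups, and holds 69.0% links.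

The data stem from a simulated flask with constants of no real substance; the scatter is artificial.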